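## Retrosynthetic overview
- Sophoranone (**1**) is disconnected at the C2–aryl bond. The forward step is an enantioselective Pd(II)/PyOx conjugate arylation of the flat, achiral 7‑hydroxy‑8‑prenylchromone (**2**) with the symmetric arylboronic acid (4‑hydroxy‑3,5‑diprenylphenyl)boronic acid (**3**). It breaks the pseudo‑aromatic pyranone C2=C3 bond and sets C2 in one operation.
- Chromone **2** comes from 2,4‑dihydroxyacetophenone (**4**) by C3‑prenylation (to **5**) and one‑carbon pyranone annulation.
- Boronic acid **3** comes from 4‑bromophenol (**6**) by double ortho‑C‑prenylation (to **7**) and Br/B exchange.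
- Ring order: ring A is already present in **4**, ring C is formed in step 2, and ring B is attached intact in the last step, which also creates the only stereocentre.

Assumption: the target is (2S), which I derived from the SMILES. The (R)‑configured t‑Bu‑PyOx ligand is assumed to give the (S)‑flavanone; this would be confirmed by ligand‑enantiomer screening and optical rotation. Every other step is achiral.

## Route

**Step 1**
Reactants: **4** 2,4‑dihydroxyacetophenone; **8** prenyl bromide (1‑bromo‑3‑methylbut‑2‑ene)
Product: **5** 1‑[2,4‑dihydroxy‑3‑(3‑methylbut‑2‑enyl)phenyl]ethanone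
Conditions: **8** (1.0 equiv), KOH (2.5 equiv), MeOH/H2O 1:1, 0 °C → rt, 12 h; chromatographic removal of the 5‑prenyl isomer
Reagents that add atoms: prenyl bromide, CC(C)=CCBr
Why: In aqueous KOH the phenoxide is H‑bond solvated at oxygen, so alkylation occurs at carbon, at the position flanked by both oxygens (C3), via a transient dearomatised dienone that re‑tautomerises (ortho‑selective C‑alkylation of a phenoxide).

**Step 2**
Reactants: **5**; **9** N,N‑dimethylformamide dimethyl acetal (DMF‑DMA)
Product: **2** 7‑hydroxy‑8‑(3‑methylbut‑2‑enyl)‑4H‑chromen‑4‑one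
Conditions: one pot. (i) **9** (3 equiv), toluene, 110 °C, 4 h. (ii) Concentrate, EtOH, 3 M HCl, 50 °C, 2 h.
Reagents that add atoms: DMF‑DMA, CN(C)C(OC)OC (supplies C2 of the chromone as CH)
Why: DMF‑DMA converts the acetyl CH3 into an enaminone, and acid‑mediated phenol addition/Me2NH elimination closes the pyranone (enaminone–chromone annulation), so ring C forms with no stereocentre.

**Step 3**
Reactants: **6** 4‑bromophenol; **8** prenyl bromide
Product: **7** 4‑bromo‑2,6‑bis(3‑methylbut‑2‑enyl)phenol
Conditions: **8** (2.6 equiv), NaOH (2.8 equiv), H2O, 0 °C → rt, 16 h; chromatography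
Reagents that add atoms: prenyl bromide, CC(C)=CCBr (two prenyl groups)
Why: The same aqueous‑phenoxide C‑alkylation occurs twice, at both ortho positions, because para is blocked by Br, and gives the symmetric 2,6‑diprenylphenol.

**Step 4**
Reactants: **7**; **10** triisopropyl borate
Product: **3** (4‑hydroxy‑3,5‑bis(3‑methylbut‑2‑enyl)phenyl)boronic acid
Conditions: n‑BuLi (2.3 equiv), THF, –78 °C, 45 min; **10** (3 equiv), –78 °C → rt; then 1 M HCl, rt
Reagents that add atoms: B(OiPr)3, CC(C)OB(OC(C)C)OC(C)C (supplies B(OH)2 after hydrolysis)
Why: The first equivalent of n‑BuLi forms the lithium phenoxide, which protects OH, and the second does Li–Br exchange; the aryllithium is trapped by borate and hydrolysed (lithium–halogen exchange/borylation).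

**Step 5 (key step)**
Reactants: **2**; **3** (3 equiv); **11** (R)‑4‑tert‑butyl‑2‑(pyridin‑2‑yl)‑4,5‑dihydrooxazole ((R)‑t‑Bu‑PyOx, chiral ligand)
Product: **1** sophoranone, (2S)‑7,4'‑dihydroxy‑8,3',5'‑triprenylflavanone
Conditions: Pd(OCOCF3)2 (10 mol %), **11** (12 mol %), NH4PF6 (20 mol %), ClCH2CH2Cl/H2O (20:1), N2, 60 °C, 24 h; neutral work‑up, chromatography on silica with no base
Reagents that add atoms: none (the C3 hydrogen comes from water/TFA)
Why: Proposed new method: this exact coupling (free phenols and three prenyl groups on the two partners) is not precedented, and the closest known reaction type is Pd(II)/PyOx Hayashi–Miyaura‑type conjugate arylation of chromones and β‑substituted cyclic enones. Transmetalation of ArB(OH)2 onto cationic (PyOx)Pd+ gives Ar–Pd+, and the tert‑butyl group of the ligand blocks one quadrant of the planar substrate, so enantio‑determining insertion of the chromone C2=C3 bond occurs on one face and sets C2 by enantiotopic‑face differentiation. Protodepalladation of the Pd‑enolate (TFA/H2O) should be faster than β‑O elimination, which would open the ring. The acidic conditions and neutral work‑up avoid retro‑oxa‑Michael racemisation of C2. No oxidant is present, so Wacker‑type cyclisation onto the prenyl groups has no turnover path.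

## Compound list
1 | sophoranone, (2S)‑7,4'‑dihydroxy‑8,3',5'‑triprenylflavanone | CC(C)=CCc1cc([C@@H]2CC(=O)c3ccc(O)c(CC=C(C)C)c3O2)cc(CC=C(C)C)c1O | target
2 | 7‑hydroxy‑8‑prenylchromone | O=c1ccoc2c1ccc(O)c2CC=C(C)C | intermediate
3 | (4‑hydroxy‑3,5‑diprenylphenyl)boronic acid | CC(C)=CCc1cc(B(O)O)cc(CC=C(C)C)c1O | intermediate
4 | 2,4‑dihydroxyacetophenone | CC(=O)c1ccc(O)cc1O | starting material
5 | 2,4‑dihydroxy‑3‑prenylacetophenone | CC(=O)c1ccc(O)c(CC=C(C)C)c1O | intermediate
6 | 4‑bromophenol | Oc1ccc(Br)cc1 | starting material
7 | 4‑bromo‑2,6‑diprenylphenol | CC(C)=CCc1cc(Br)cc(CC=C(C)C)c1O | intermediate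
8 | prenyl bromide | CC(C)=CCBr | starting material
9 | DMF‑DMA | CN(C)C(OC)OC | starting material
10 | triisopropyl borate | CC(C)OB(OC(C)C)OC(C)C | starting material
11 | (R)‑4‑tert‑butyl‑2‑(pyridin‑2‑yl)‑4,5‑dihydrooxazole ((R)‑t‑Bu‑PyOx) | CC(C)(C)[C@@H]1COC(=N1)c1ccccn1 | starting material (commercial chiral ligand)

## Totals
Total steps: 5. Longest linear sequence: 3 steps (4 → 5 → 2 → 1, or 6 → 7 → 3 → 1).

## Three steps most likely to fail
1. **Step 5 (key arylation).** The 7‑OH chromone is a poor acceptor, and ring opening or low ee is possible.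
   - Fallback: change to a chalcone route. Make 4‑hydroxy‑3,5‑diprenylbenzaldehyde from **7** (n‑BuLi then DMF), do a Claisen–Schmidt condensation with **5**, and cyclise the 2'‑hydroxychalcone with a chiral bifunctional (cinchona‑thiourea or iminophosphorane) oxa‑Michael catalyst.
2. **Step 3 (double C‑prenylation in water).** It may give O‑prenylation, mono‑prenylation, para‑ipso dienone products and a low yield.
   - Fallback: build the two prenyl groups from allyl. Do O‑allylation and aromatic Claisen rearrangement on **6**, repeat to give 2,6‑diallyl‑4‑bromophenol, then bis cross‑metathesis with 2‑methyl‑2‑butene (Hoveyda–Grubbs II).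
3. **Step 1 (C3 vs C5 regioselectivity).** Both positions are nucleophilic and the yield is modest.
   - Fallback: do 4‑O‑allylation (K2CO3), Claisen rearrangement to the 3‑allyl phenol, and olefin cross‑metathesis with 2‑methyl‑2‑butene to install the prenyl group.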